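Compound numbers are those of the steps and of the compound list below. Shorthand used throughout: Ar = 4-(benzyloxy)-3-methoxyphenyl; BF = the (2R,3R)-2-Ar-3-[(tert-butyldiphenylsilyloxy)methyl]-7-methoxy-2,3-dihydrobenzofuran-5-yl group. Primed locants belong to the dihydrobenzofuran, unprimed locants to the tetrahydrofuran (steps 12–18) or to the chromone and chromanone (steps 3–6).

## Analysis of the target

The target joins two oxygen heterocycles through an aryl–carbon bond. One is a tetrahydrofuran: O1, C2 with a 4-hydroxy-3-methoxybenzyl group, C3 with OH, C4 with CH2OH, C5 with the aryl group. The other is a 2-aryl-3-(hydroxymethyl)-7-methoxy-2,3-dihydrobenzofuran (O1', C2', C3', C3a'–C7a') bonded to C5 through C5'. There are six stereocentres, (2S,3S,4S,5S) and (2'R,3'R). In the tetrahydrofuran the C2 benzyl and C5 aryl groups are cis, the C3 hydroxyl is cis to the benzyl group and trans to the C4 hydroxymethyl group, and the latter is trans to the C5 aryl group. In the dihydrobenzofuran the aryl and hydroxymethyl groups are cis. The two stereo-clusters are separated by a benzene ring and cannot control each other, so each needs its own source of absolute configuration. The sensitive groups are two free guaiacyl phenols and two benzylic ether bonds, C5–O1 and C2'–O1', each para to an oxygen substituent. These bonds ionise under acid and can be cut by hydrogenolysis. The main difficulty is the cis-dihydrobenzofuran: it is the less stable isomer and epimerises through ionisation at C2' or, at the ester stage, through enolisation at C3'. The strategy rests on one structural feature: C3' and its CH2OH carbon correspond to C3 and the C4 carbonyl carbon of a 2-arylchroman-4-one. The dihydrobenzofuran is thus a flavanone with one ring atom fewer, in which the aryl carbon C4a has moved from C4 to C3.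

## Retrosynthetic reasoning

**Unmasking (30 ⇒ 29 ⇒ 28).** The last two operations only free oxygen functions. The phenols are carried as benzyl ethers (29) and the C3' hydroxymethyl group as a tert-butyldiphenylsilyl ether (28). Aryl benzyl ethers are the benzyl ethers that hydrogenolyse fastest, so the benzylic ring bonds C5–O1 and C2'–O1' are exposed to hydrogen and palladium only briefly. An alkyl benzyl ether on the C3' arm would need much longer, so that arm is silylated and freed by fluoride.

**C3 carbinol and C4 branch (28 ⇒ 27 ⇒ 25).** The C3–OH/C4–CH2OH pair is a 1,3-diol, an aldol pattern. Removing the C3 hydrogen gives β-hydroxy ketone 27, and cutting the C4–CH2OH bond gives ketone 25. The cut is made here because both centres can be set by their neighbours. The one-carbon electrophile enters C4 opposite the C5 aryl group, and the new hydroxyl then delivers hydride to C3 on its own face. The forward steps must enolise 25 towards C4 and not towards C2.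

**Tetrahydrofuran ring and union of the halves (25 ⇒ 24 ⇒ 23 ⇒ 21 + 16).** The ring is opened at C4–C5, between the enolisable methylene and the benzylic, oxygen-bearing carbon. Heterolysis there gives an enolate and an aryl-stabilised oxocarbenium ion, the pair that enol acetal 24 releases under a Lewis acid (Petasis–Ferrier rearrangement). 24 comes from dioxolanone 23 by carbonyl methylenation, and 23 from hydroxy acid 21 and aldehyde 16 by acetal formation. A cut at O1–C5 instead would require a stereodefined open chain first. With the chosen cut the molecule falls into two halves of similar size, C2 is bought with 21, and C5 is set cis to it during ring closure.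

**Hydroxy acid (21 ⇒ 20 ⇒ 17 + 18).** The single stereocentre of this half is not created but purchased in epoxide 18. Cutting the aryl–CH2 bond leads to aryl bromide 17 as the source of the nucleophile and to 18 as the electrophile; ester 20 is then saponified to 21.

**Aldehyde (16 ⇒ 15 ⇒ 14 ⇒ 13).** These are changes of oxidation level and protection only. Both one-carbon arms, on C5' and on C3', are ester carbons in 13. They are reduced together (14), the benzylic one alone is reoxidised (15), and the other is silylated (16).

**Key disconnection (13 ⇒ 10).** In 13 the bond C3'–C3a' is cut and C3a' is reconnected to the ester carbon on C3'. This turns the five-membered ring into the six-membered ring of diazo ketone 10, with the ester carbon as the C4 carbonyl. The gain is that 10 has only one stereocentre, C2, and that centre can be set on a flat chromone by catalysis. The forward ring contraction then supplies the ring, the C3'–C3a' bond, the C3' centre and the ester carbon in one operation. It must make the aryl carbon migrate rather than the C2 hydrogen, and it must protonate the resulting enol on the face away from the C2' aryl group.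

**Diazo ketone (10 ⇒ 7 ⇒ 5 + 6).** The diazo group is placed on the C3 methylene of flavanone 7 by diazo transfer. The C2–aryl bond of 7 is cut to give chromone 5 and boronic acid 6. This is the only point in this half where an external chiral influence is needed.

**Chromone (5 ⇒ 3 ⇒ 2 ⇒ 1).** C2 of the chromone is a one-carbon unit added to the acetyl group of 3. The ester of 3 comes from bromide 2 by carbonylation, and 2 from purchased acetophenone 1 by bromination para to the phenol.

## Alternatives that were turned down

**Alternative 1:** The tetrahydrofuran is traced back, through a ring-expanded lactone, to cyclobutanone A1, which is cut across two ring bonds into dichloroketene A3 and chiral Z-enol ether A2.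
- Forward key step: A3, made in the flask, adds across the electron-rich double bond of A2. The β-carbon bonds to the ketene carbonyl carbon (future C2–carbonyl bond) and the oxygen-bearing carbon to the CCl2 carbon (future C3–C4 bond). The Z geometry becomes the cis relationship of C2 and C3, and the auxiliary shields one face. A Baeyer–Villiger ring expansion steered by the chlorine atoms would then give the five-membered oxygen ring.
- For it: the cis C2-benzyl/C3-oxygen pair is fixed in one concerted step under reliable auxiliary control, with C3 at the right oxidation level from the start.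
- Against it: A1 holds only two of the six stereocentres. The C4 branch and the C5 aryl group would still have to be added to a lactone. The whole dihydrobenzofuran would have to be introduced as an aryl-metal and the resulting lactol reduced under Lewis acid, conditions under which C2'–O1' can ionise. The auxiliary is stoichiometric, must be made and removed, and the chlorine atoms must be taken out.
- Comparison: on the C2/C3 pair it is stronger than the chosen route, which sets C3 only late by a directed reduction. The chosen route instead solves the harder problem, the cis-dihydrobenzofuran, in one ring contraction, takes C2 from a purchased epoxide, and joins two halves convergently in fewer steps.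

**Alternative 2:** The C4–C5 bond of the tetrahydrofuran is cut, leading from ketone A4 to enol acetal A5.
- Forward key step: an aluminium Lewis acid ionises A5 to an enolate and an aryl oxocarbenium ion, which recombine to A4 with the 2,5-cis arrangement.
- For it: it is convergent, transfers the configuration of the lactic acid carbon to C2, and sets C5 in the same step.
- Against it: as a strategy it does not address the cis-dihydrobenzofuran, which enters as a finished aldehyde. The closure is formally 5-endo. The Lewis acid meets the acid-sensitive C2'–O1' bond. The benzyl ether on the C3' arm of A4 would force a long final hydrogenolysis.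
- Comparison: for the tetrahydrofuran it is exactly as strong as the chosen route, because the chosen route uses this same rearrangement for the union of the halves (step 14). What the chosen strategy adds is a short, catalytic-asymmetric entry to the cis-dihydrobenzofuran aldehyde, and a silyl group in place of the benzyl group on the C3' arm.

**Alternative 3:** The O1'–C2' bond of the dihydrobenzofuran is cut, leading from A6 to the open-chain phenol A7, whose two stereocentres come from an auxiliary-controlled syn-aldol reaction.
- Forward key step: under Mitsunobu conditions the ortho phenol of A7 displaces the activated benzylic hydroxyl with inversion and closes the cis ring of A6.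
- For it: both centres are set by one of the most predictable reactions available. The sulfonate on the C2' aryl ring damps ionisation, and the bromide is a handle for the later formyl group.
- Against it: the displacement takes place at a secondary benzylic carbon next to a branched centre, with a hindered, doubly ortho-substituted phenol as the nucleophile. Any ionisation leaks to the more stable trans ring. The sulfonate and the bromide each cost extra steps, and the auxiliary is stoichiometric.
- Comparison: it is stronger in predictability of absolute configuration. The chosen route offers one catalytic asymmetric step whose centre relays to C3', an ester already in place at C5', and a shorter path to aldehyde 16.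

Key step: step 6

Assumption: 1, 6, 17 and 18 are taken as purchasable, and the (S)-pyridine–oxazoline ligand is assumed to give the 2R flavanone by the facial sense it shows with cyclic enones; the mirror-image ligand would be used if the sense were opposite.

## Steps

Step 1
Reactants: 1 2'-hydroxy-3'-methoxyacetophenone
Product: 2 5'-bromo-2'-hydroxy-3'-methoxyacetophenone
Conditions: NBS, MeCN, 0 °C → rt
Reagents that add atoms: N-bromosuccinimide, O=C1CCC(=O)N1Br
Why: Electrophilic aromatic bromination; the phenol directs to its para position C5' because both ortho positions are occupied, and the hydrogen-bonded acetyl group is not brominated under these conditions.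

Step 2
Reactants: 2 5'-bromo-2'-hydroxy-3'-methoxyacetophenone
Product: 3 methyl 3-acetyl-4-hydroxy-5-methoxybenzoate
Conditions: CO (1 atm), Pd(OAc)2 (2 mol%), Xantphos (4 mol%), Et3N, MeOH–toluene, 70 °C
Reagents that add atoms: carbon monoxide, [C-]#[O+]; methanol, CO
Why: Palladium-catalysed methoxycarbonylation of an aryl bromide (oxidative addition to zerovalent palladium, CO insertion, methanolysis). It is preferred to a Fries route because hot AlCl3 would attack the methyl ether next to the phenol.

Step 3
Reactants: 3 methyl 3-acetyl-4-hydroxy-5-methoxybenzoate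
Product: 5 methyl 8-methoxy-4-oxo-4H-chromene-6-carboxylate, via enaminone 4 (not isolated)
Conditions: Me2NCH(OMe)2, toluene, 100 °C; evaporate; conc. HCl, CH2Cl2, rt
Reagents that add atoms: N,N-dimethylformamide dimethyl acetal, COC(OC)N(C)C
Why: Standard chromone synthesis from a 2-hydroxyacetophenone: enaminone formation at the acetyl methyl group, then acid-promoted conjugate addition of the phenol and loss of dimethylamine.

Step 4
Reactants: 5 methyl 8-methoxy-4-oxo-4H-chromene-6-carboxylate; 6 (4-benzyloxy-3-methoxyphenyl)boronic acid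
Product: 7 methyl (2R)-2-Ar-8-methoxy-4-oxochroman-6-carboxylate
Conditions: 6 (1.5 equiv), Pd(OCOCF3)2 (5 mol%), (S)-4-tert-butyl-2-(pyridin-2-yl)-4,5-dihydrooxazole (6 mol%), NH4PF6 (30 mol%), H2O (5 equiv), ClCH2CH2Cl, 60 °C
Reagents that add atoms: none
Why: Asymmetric conjugate addition of an arylboronic acid to a chromone under cationic divalent palladium with a pyridine–oxazoline ligand: transmetalation, face-selective carbopalladation of C2=C3, and protonolysis of the palladium enolate by water. The ligand sets C2 as R, and the near-neutral medium should not open the flavanone.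

Step 5
Reactants: 7 methyl (2R)-2-Ar-8-methoxy-4-oxochroman-6-carboxylate
Product: 10 methyl (2S)-2-Ar-3-diazo-8-methoxy-4-oxochroman-6-carboxylate, via lithium enolate 8 (not isolated), via 3-trifluoroacetyl ketone 9 (not isolated)
Conditions: LiN(SiMe3)2, THF, −78 °C; CF3CO2CH2CF3, −78 °C; aq. HCl; then MsN3, Et3N, H2O (1 equiv), MeCN, rt
Reagents that add atoms: methanesulfonyl azide, CS(=O)(=O)N=[N+]=[N-]; 2,2,2-trifluoroethyl trifluoroacetate, O=C(OCC(F)(F)F)C(F)(F)F (its CF3CO group is held in 9 only); LiN(SiMe3)2, [Li]N([Si](C)(C)C)[Si](C)(C)C (its lithium is held in 8 only)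
Why: Detrifluoroacetylative diazo transfer, a Regitz-type transfer to an activated 1,3-dicarbonyl compound: kinetic enolisation and C-acylation at −78 °C, then azide transfer with loss of the acyl group as the N-acyl sulfonamide. The low temperature should keep enolate 8 from opening by retro-oxa-Michael reaction; C2 keeps its geometry, and the descriptor changes to S only because C3 gains priority.

Step 6
Reactants: 10 methyl (2S)-2-Ar-3-diazo-8-methoxy-4-oxochroman-6-carboxylate
Product: 13 dimethyl (2R,3S)-2-Ar-7-methoxy-2,3-dihydrobenzofuran-3,5-dicarboxylate (cis), via ketene 11 (not isolated), via ester enol 12 (not isolated)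
Conditions: hν (365 nm, Pyrex), degassed MeOH–CH2Cl2 4:1, 0 °C; evaporation without base
Reagents that add atoms: methanol, CO
Why: This is a photochemical Wolff rearrangement of a cyclic 2-diazo ketone; the closest known cases are the ring contractions of 2-diazo-1-tetralones and 3-diazochroman-4-ones to indane and dihydrobenzofuran carboxylates. The ring holds the diazo and carbonyl groups s-Z, so excitation expels N2 in step with the 1,2-shift of aryl carbon C4a from C4 to C3; this forms the C3'–C3a' bond and ketene 11, which methanol converts into ester enol 12 and then 13. The five-membered ring arises by contraction of the six-membered ring through this 1,2-shift and not by an end-to-end cyclisation, so no exo or endo mode applies. C2' is a bystander and keeps the configuration set in step 4. The new centre C3' is set under substrate control when enol 12 is protonated on the face away from the C2' aryl group, which places the ester cis to that group. The step needs aryl migration to win over 1,2-shift of the C2 hydrogen (which would give the flavone) and over O–H insertion; the fixed s-Z geometry and direct, unsensitised irradiation favour the concerted singlet path. It also needs the kinetic cis ester to survive, which neutral methanol at 0 °C and a base-free work-up should secure. Methanol as the trap matches the methyl ester already present, so no ester exchange can arise.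

Step 7
Reactants: 13 dimethyl (2R,3S)-2-Ar-7-methoxy-2,3-dihydrobenzofuran-3,5-dicarboxylate
Product: 14 [(2R,3R)-2-Ar-3-(hydroxymethyl)-7-methoxy-2,3-dihydrobenzofuran-5-yl]methanol
Conditions: LiAlH4, THF, −20 → 0 °C; H2O, 15% NaOH
Reagents that add atoms: none
Why: Hydride reduction of both esters; at low temperature hydride addition to the C3' ester is faster than its enolisation, so the cis relationship is kept, and the benzyl ether is inert.

Step 8
Reactants: 14 [(2R,3R)-2-Ar-3-(hydroxymethyl)-7-methoxy-2,3-dihydrobenzofuran-5-yl]methanol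
Product: 15 (2R,3R)-2-Ar-3-(hydroxymethyl)-7-methoxy-2,3-dihydrobenzofuran-5-carbaldehyde
Conditions: MnO2 (activated), CH2Cl2, rt
Reagents that add atoms: none
Why: Activated MnO2 oxidises only the benzylic alcohol on the electron-rich ring; the CH2OH group on C3' is not benzylic and stays.

Step 9
Reactants: 15 (2R,3R)-2-Ar-3-(hydroxymethyl)-7-methoxy-2,3-dihydrobenzofuran-5-carbaldehyde
Product: 16 BF-carbaldehyde: (2R,3R)-2-Ar-3-[(tert-butyldiphenylsilyloxy)methyl]-7-methoxy-2,3-dihydrobenzofuran-5-carbaldehyde
Conditions: t-BuPh2SiCl, imidazole, DMF, 0 °C → rt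
Reagents that add atoms: tert-butyl(chloro)diphenylsilane, CC(C)(C)[Si](Cl)(c1ccccc1)c1ccccc1
Why: Standard silylation of a primary alcohol under conditions that leave the aldehyde alone. A silyl ether is chosen over a benzyl ether so that the final hydrogenolysis has only two aryl benzyl ethers to cleave.

Step 10
Reactants: 17 1-(benzyloxy)-4-bromo-2-methoxybenzene; 18 methyl (2S)-oxirane-2-carboxylate
Product: 20 methyl (2S)-3-Ar-2-hydroxypropanoate, via arylmagnesium bromide 19 (not isolated)
Conditions: Mg, THF, reflux; then 18, CuI (10 mol%), THF, −40 → −20 °C; aq. NH4Cl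
Reagents that add atoms: magnesium, [Mg] (held in 19 only)
Why: Copper-catalysed SN2 opening of a glycidic ester by an aryl Grignard reagent at the unsubstituted C3. The stereocentre is not touched, so the S configuration of 18 is carried into 20, and at low temperature the organocopper species leaves the ester alone.

Step 11
Reactants: 20 methyl (2S)-3-Ar-2-hydroxypropanoate
Product: 21 (2S)-3-Ar-2-hydroxypropanoic acid
Conditions: LiOH·H2O, THF–H2O, 0 °C → rt; then 1 M HCl
Reagents that add atoms: lithium hydroxide, [Li+].[OH-]
Why: Saponification; the α-hydrogen of an α-hydroxy ester is not labile enough to racemise under these mild conditions.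

Step 12
Reactants: 21 (2S)-3-Ar-2-hydroxypropanoic acid; 16 BF-carbaldehyde
Product: 23 (2S,5S)-5-(Ar-methyl)-2-BF-1,3-dioxolan-4-one (cis), via bis(trimethylsilyl) derivative 22 (not isolated)
Conditions: HN(SiMe3)2, Me3SiCl (cat.), CH2Cl2, 40 °C; evaporate; then 16, Me3SiOTf (10 mol%), CH2Cl2, −78 °C; pyridine
Reagents that add atoms: hexamethyldisilazane, C[Si](C)(C)N[Si](C)(C)C (its Me3Si groups are held in 22 only)
Why: Silyl-modified acetalisation: the bis-silylated hydroxy acid condenses with the aldehyde under Me3SiOTf catalysis with loss of (Me3Si)2O, and the cis dioxolanone is favoured. The acetal configuration is erased again in step 14, and the lactic stereocentre is not involved.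

Step 13
Reactants: 23 (2S,5S)-5-(Ar-methyl)-2-BF-1,3-dioxolan-4-one
Product: 24 (2S,5S)-5-(Ar-methyl)-2-BF-4-methylidene-1,3-dioxolane
Conditions: Cp2TiMe2 (2.5 equiv), toluene–THF, 65 °C, dark; filtration through basic Al2O3
Reagents that add atoms: Cp2TiMe2 (dimethyltitanocene), C[Ti](C)(C1C=CC=C1)C1C=CC=C1
Why: Titanium-based carbonyl methylenation of a lactone through Cp2Ti=CH2. The reagent is not basic, tolerates the acetal and the ethers, and gives the acid-labile enol ether needed next.

Step 14
Reactants: 24 (2S,5S)-5-(Ar-methyl)-2-BF-4-methylidene-1,3-dioxolane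
Product: 25 (2S,5S)-2-(Ar-methyl)-5-BF-dihydrofuran-3(2H)-one (2,5-cis)
Conditions: Me2AlCl (1.5 equiv), CH2Cl2, −78 → −30 °C; aq. NaHCO3
Reagents that add atoms: none
Why: Petasis–Ferrier rearrangement: Me2AlCl ionises the acetal to an aluminium enolate and an aryl-stabilised oxocarbenium ion, which recombine by forming the C4–C5 bond. Closure through an envelope with both substituents pseudo-equatorial sets C5 cis to the C2 benzyl group, whose configuration comes from 21.

Step 15
Reactants: 25 (2S,5S)-2-(Ar-methyl)-5-BF-dihydrofuran-3(2H)-one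
Product: 27 (2S,4R,5S)-2-(Ar-methyl)-5-BF-4-(hydroxymethyl)dihydrofuran-3(2H)-one, via lithium enolate 26 (not isolated)
Conditions: LiN(i-Pr)2, THF, −78 °C; CH2O (gas, from cracked paraformaldehyde), −78 °C; aq. NH4Cl
Reagents that add atoms: formaldehyde, C=O; LiN(i-Pr)2, [Li]N(C(C)C)C(C)C (its lithium is held in 26 only)
Why: Aldol reaction with formaldehyde: the amide base deprotonates kinetically at the C4 methylene rather than at the alkoxy-substituted C2 methine. Formaldehyde adds to the enolate face opposite the C5 aryl group, which sets C4 with CH2OH trans to that group.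

Step 16
Reactants: 27 (2S,4R,5S)-2-(Ar-methyl)-5-BF-4-(hydroxymethyl)dihydrofuran-3(2H)-one
Product: 28 (2S,3S,4S,5S)-2-(Ar-methyl)-5-BF-4-(hydroxymethyl)tetrahydrofuran-3-ol
Conditions: Me4NBH(OAc)3, MeCN–AcOH 1:1, −30 °C
Reagents that add atoms: none
Why: Evans–Saksena reduction: the primary hydroxyl binds boron and delivers hydride to the C3 ketone on its own face. This is also the face opposite the C2 benzyl and C5 aryl groups, so the C3 hydroxyl ends up trans to the C4 arm and cis to the benzyl group.

Step 17
Reactants: 28 (2S,3S,4S,5S)-2-(Ar-methyl)-5-BF-4-(hydroxymethyl)tetrahydrofuran-3-ol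
Product: 29 (2S,3S,4S,5S)-2-(Ar-methyl)-5-[(2R,3R)-2-Ar-3-(hydroxymethyl)-7-methoxy-2,3-dihydrobenzofuran-5-yl]-4-(hydroxymethyl)tetrahydrofuran-3-ol
Conditions: Bu4NF, THF, 0 °C → rt
Reagents that add atoms: none
Why: Fluoride cleavage of the silyl ether; benzyl ethers and the benzylic ring ethers are inert to it.

Step 18
Reactants: 29 (2S,3S,4S,5S)-2-(Ar-methyl)-5-[(2R,3R)-2-Ar-3-(hydroxymethyl)-7-methoxy-2,3-dihydrobenzofuran-5-yl]-4-(hydroxymethyl)tetrahydrofuran-3-ol
Product: 30 target CNP0179668.1
Conditions: H2 (1 atm), 10% Pd/C, EtOAc–EtOH, rt, stopped at full debenzylation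
Reagents that add atoms: none
Why: Hydrogenolysis of the two aryl benzyl ethers, which cleave much faster than the benzylic ring bonds C5–O1 and C2'–O1'. A neutral solvent and a short exposure should protect those bonds and the free phenols.

## Compound list

1 | 2'-hydroxy-3'-methoxyacetophenone | CC(=O)c1cccc(OC)c1O | starting material
2 | 5'-bromo-2'-hydroxy-3'-methoxyacetophenone | CC(=O)c1cc(Br)cc(OC)c1O | intermediate
3 | methyl 3-acetyl-4-hydroxy-5-methoxybenzoate | COC(=O)c1cc(OC)c(O)c(C(C)=O)c1 | intermediate
4 | methyl 3-[(2E)-3-(dimethylamino)prop-2-enoyl]-4-hydroxy-5-methoxybenzoate | COC(=O)c1cc(OC)c(O)c(C(=O)/C=C/N(C)C)c1 | intermediate (not isolated)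
5 | methyl 8-methoxy-4-oxo-4H-chromene-6-carboxylate | COC(=O)c1cc(OC)c2c(c1)C(=O)C=CO2 | intermediate
6 | (4-benzyloxy-3-methoxyphenyl)boronic acid | COc1cc(B(O)O)ccc1OCc1ccccc1 | starting material
7 | methyl (2R)-2-[4-(benzyloxy)-3-methoxyphenyl]-8-methoxy-4-oxochroman-6-carboxylate | COC(=O)c1cc(OC)c2c(c1)C(=O)C[C@H](c1ccc(OCc3ccccc3)c(OC)c1)O2 | intermediate
8 | lithium (2R)-2-[4-(benzyloxy)-3-methoxyphenyl]-8-methoxy-6-(methoxycarbonyl)-2H-chromen-4-olate | COC(=O)c1cc(OC)c2c(c1)C(O[Li])=C[C@H](c1ccc(OCc3ccccc3)c(OC)c1)O2 | intermediate (not isolated)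
9 | methyl (2R)-2-[4-(benzyloxy)-3-methoxyphenyl]-8-methoxy-4-oxo-3-(trifluoroacetyl)chroman-6-carboxylate (C3 epimers and enol form) | COC(=O)c1cc(OC)c2c(c1)C(=O)C(C(=O)C(F)(F)F)[C@H](c1ccc(OCc3ccccc3)c(OC)c1)O2 | intermediate (not isolated)
10 | methyl (2S)-2-[4-(benzyloxy)-3-methoxyphenyl]-3-diazo-8-methoxy-4-oxochroman-6-carboxylate | COC(=O)c1cc(OC)c2c(c1)C(=O)C(=[N+]=[N-])[C@H](c1ccc(OCc3ccccc3)c(OC)c1)O2 | intermediate
11 | methyl (2S)-2-[4-(benzyloxy)-3-methoxyphenyl]-7-methoxy-3-(oxomethylidene)-2,3-dihydrobenzofuran-5-carboxylate (ketene) | COC(=O)c1cc(OC)c2c(c1)C(=C=O)[C@H](c1ccc(OCc3ccccc3)c(OC)c1)O2 | intermediate (not isolated)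
12 | methyl (2S)-2-[4-(benzyloxy)-3-methoxyphenyl]-3-[hydroxy(methoxy)methylidene]-7-methoxy-2,3-dihydrobenzofuran-5-carboxylate (ester enol) | COC(=O)c1cc(OC)c2c(c1)C(=C(O)OC)[C@H](c1ccc(OCc3ccccc3)c(OC)c1)O2 | intermediate (not isolated)
13 | dimethyl (2R,3S)-2-[4-(benzyloxy)-3-methoxyphenyl]-7-methoxy-2,3-dihydrobenzofuran-3,5-dicarboxylate (cis) | COC(=O)c1cc(OC)c2c(c1)[C@H](C(=O)OC)[C@H](c1ccc(OCc3ccccc3)c(OC)c1)O2 | intermediate
14 | [(2R,3R)-2-[4-(benzyloxy)-3-methoxyphenyl]-3-(hydroxymethyl)-7-methoxy-2,3-dihydrobenzofuran-5-yl]methanol | OCc1cc(OC)c2c(c1)[C@H](CO)[C@H](c1ccc(OCc3ccccc3)c(OC)c1)O2 | intermediate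
15 | (2R,3R)-2-[4-(benzyloxy)-3-methoxyphenyl]-3-(hydroxymethyl)-7-methoxy-2,3-dihydrobenzofuran-5-carbaldehyde | O=Cc1cc(OC)c2c(c1)[C@H](CO)[C@H](c1ccc(OCc3ccccc3)c(OC)c1)O2 | intermediate
16 | (2R,3R)-2-[4-(benzyloxy)-3-methoxyphenyl]-3-[(tert-butyldiphenylsilyloxy)methyl]-7-methoxy-2,3-dihydrobenzofuran-5-carbaldehyde | O=Cc1cc(OC)c2c(c1)[C@H](CO[Si](c1ccccc1)(c1ccccc1)C(C)(C)C)[C@H](c1ccc(OCc3ccccc3)c(OC)c1)O2 | intermediate
17 | 1-(benzyloxy)-4-bromo-2-methoxybenzene | COc1cc(Br)ccc1OCc1ccccc1 | starting material
18 | methyl (2S)-oxirane-2-carboxylate | COC(=O)[C@@H]1CO1 | starting material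
19 | [4-(benzyloxy)-3-methoxyphenyl]magnesium bromide | COc1cc([Mg]Br)ccc1OCc1ccccc1 | intermediate (not isolated)
20 | methyl (2S)-3-[4-(benzyloxy)-3-methoxyphenyl]-2-hydroxypropanoate | COC(=O)[C@@H](O)Cc1ccc(OCc2ccccc2)c(OC)c1 | intermediate
21 | (2S)-3-[4-(benzyloxy)-3-methoxyphenyl]-2-hydroxypropanoic acid | OC(=O)[C@@H](O)Cc1ccc(OCc2ccccc2)c(OC)c1 | intermediate
22 | trimethylsilyl (2S)-3-[4-(benzyloxy)-3-methoxyphenyl]-2-(trimethylsilyloxy)propanoate | C[Si](C)(C)OC(=O)[C@@H](O[Si](C)(C)C)Cc1ccc(OCc2ccccc2)c(OC)c1 | intermediate (not isolated)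
23 | (2S,5S)-5-[4-(benzyloxy)-3-methoxybenzyl]-2-BF-1,3-dioxolan-4-one (cis) | O=C1O[C@@H](c2cc(OC)c3c(c2)[C@H](CO[Si](c2ccccc2)(c2ccccc2)C(C)(C)C)[C@H](c2ccc(OCc4ccccc4)c(OC)c2)O3)O[C@H]1Cc1ccc(OCc2ccccc2)c(OC)c1 | intermediate
24 | (2S,5S)-5-[4-(benzyloxy)-3-methoxybenzyl]-2-BF-4-methylidene-1,3-dioxolane | C=C1O[C@@H](c2cc(OC)c3c(c2)[C@H](CO[Si](c2ccccc2)(c2ccccc2)C(C)(C)C)[C@H](c2ccc(OCc4ccccc4)c(OC)c2)O3)O[C@H]1Cc1ccc(OCc2ccccc2)c(OC)c1 | intermediate
25 | (2S,5S)-2-[4-(benzyloxy)-3-methoxybenzyl]-5-BF-dihydrofuran-3(2H)-one (2,5-cis) | COc1cc(C[C@@H]2O[C@H](c3cc(OC)c4c(c3)[C@H](CO[Si](c3ccccc3)(c3ccccc3)C(C)(C)C)[C@H](c3ccc(OCc5ccccc5)c(OC)c3)O4)CC2=O)ccc1OCc1ccccc1 | intermediate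
26 | lithium (2S,5S)-2-[4-(benzyloxy)-3-methoxybenzyl]-5-BF-2,5-dihydrofuran-3-olate | COc1cc(C[C@@H]2O[C@H](c3cc(OC)c4c(c3)[C@H](CO[Si](c3ccccc3)(c3ccccc3)C(C)(C)C)[C@H](c3ccc(OCc5ccccc5)c(OC)c3)O4)C=C2O[Li])ccc1OCc1ccccc1 | intermediate (not isolated)
27 | (2S,4R,5S)-2-[4-(benzyloxy)-3-methoxybenzyl]-5-BF-4-(hydroxymethyl)dihydrofuran-3(2H)-one | COc1cc(C[C@@H]2O[C@H](c3cc(OC)c4c(c3)[C@H](CO[Si](c3ccccc3)(c3ccccc3)C(C)(C)C)[C@H](c3ccc(OCc5ccccc5)c(OC)c3)O4)[C@@H](CO)C2=O)ccc1OCc1ccccc1 | intermediate
28 | (2S,3S,4S,5S)-2-[4-(benzyloxy)-3-methoxybenzyl]-5-BF-4-(hydroxymethyl)tetrahydrofuran-3-ol | COc1cc(C[C@@H]2O[C@H](c3cc(OC)c4c(c3)[C@H](CO[Si](c3ccccc3)(c3ccccc3)C(C)(C)C)[C@H](c3ccc(OCc5ccccc5)c(OC)c3)O4)[C@@H](CO)[C@@H]2O)ccc1OCc1ccccc1 | intermediate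
29 | (2S,3S,4S,5S)-2-[4-(benzyloxy)-3-methoxybenzyl]-5-[(2R,3R)-2-[4-(benzyloxy)-3-methoxyphenyl]-3-(hydroxymethyl)-7-methoxy-2,3-dihydrobenzofuran-5-yl]-4-(hydroxymethyl)tetrahydrofuran-3-ol | COc1cc(C[C@@H]2O[C@H](c3cc(OC)c4c(c3)[C@H](CO)[C@H](c3ccc(OCc5ccccc5)c(OC)c3)O4)[C@@H](CO)[C@@H]2O)ccc1OCc1ccccc1 | intermediate
30 | (2S,3S,4S,5S)-2-(4-hydroxy-3-methoxybenzyl)-5-[(2R,3R)-2-(4-hydroxy-3-methoxyphenyl)-3-(hydroxymethyl)-7-methoxy-2,3-dihydrobenzofuran-5-yl]-4-(hydroxymethyl)tetrahydrofuran-3-ol (CNP0179668.1) | COc1cc(C[C@@H]2O[C@H](c3cc(OC)c4c(c3)[C@H](CO)[C@H](c3ccc(O)c(OC)c3)O4)[C@@H](CO)[C@@H]2O)ccc1O | target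

## Step count and least certain steps

Total step count: 18. Longest linear sequence: 16 steps (steps 1–9, then 12–18). Steps 10–11 are a two-step side branch.

**Step 6 (key step).** The most likely failure is poor facial selectivity in the ketonisation of enol 12, or later epimerisation at C3' through the ester enol. Only the one neighbouring aryl group differentiates the two faces, and the cis ester is the less stable isomer. A 1,2-shift of the activated C2 hydrogen, which would give the flavone, is the second concern. Fallback, from 10 back to 13: the photolysis is run without regard to the C3' outcome, and the crude esters are converged with NaOMe in MeOH on the trans ester, dimethyl (2R,3R)-2-Ar-7-methoxy-2,3-dihydrobenzofuran-3,5-dicarboxylate F2. F2 is deprotonated with LiN(i-Pr)2 in THF at −78 °C to the lithium ester enolate F3, which is quenched at −78 °C with the hindered proton donor 2,6-di-tert-butyl-4-methylphenol. The C3' centre is then set in a separate kinetic protonation, in which the size of the proton donor and the temperature can be chosen, and the proton should enter opposite the C2' aryl group to give 13.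

**Step 5.** Enolate 8, or the enolate of 9 under Et3N, may open by retro-oxa-Michael reaction and reclose, which would racemise C2; in a flavanone the ring oxygen is a β-leaving group. Fallback, from 7 back to 10: C3 is nitrosated under acid (isoamyl nitrite, HCl, THF–EtOH, 0 °C), which passes through the enol and not the enolate, to give methyl (2S)-2-Ar-3-(hydroxyimino)-8-methoxy-4-oxochroman-6-carboxylate F1. A Forster reaction (chloramine from aqueous NH3 and NaOCl, NaOH, 0 °C) then converts the oxime into diazo ketone 10.

**Step 14.** The recombination is formally a 5-(enolendo)-endo-trig closure. If the aluminium enolate and the well-stabilised oxocarbenium ion drift apart instead of bonding, the acetal fragments back to its components. The Lewis acid may also ionise C2'–O1' and epimerise the cis-dihydrobenzofuran. Fallback, from 21 and 16 back to 25: 21 is treated with excess MeLi (THF, −78 → 0 °C) to give (3S)-4-Ar-3-hydroxybutan-2-one F4. Two equivalents of LiN(i-Pr)2 convert F4 into dilithium (3S)-4-Ar-but-1-ene-2,3-diolate F5, which adds to 16 to give the aldol (4S)-5-Ar-1-BF-1,4-dihydroxypentan-3-one F6 as a mixture at C1. Mild acid (pyridinium p-toluenesulfonate, CH2Cl2) ionises the benzylic C1 hydroxyl and the C4 hydroxyl captures the cation. The ring is then closed at O1–C5 instead of C4–C5, and the 2,5-cis ketone 25 should form under thermodynamic control.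

**Step 15.** Deprotonation on the C2 side would scramble C2 or hydroxymethylate the wrong carbon. The β-hydroxy ketone may also lose water to the exo-methylene ketone, or react twice with formaldehyde, under basic conditions. Fallback, from 25 back to 27: enolate 26 is trapped with Me3SiCl as (2S,5S)-2-(Ar-methyl)-5-BF-3-(trimethylsilyloxy)-2,5-dihydrofuran F7, whose regiochemistry can be checked and purified. A Mukaiyama aldol reaction with aqueous formaldehyde and Yb(OTf)3 (cat.) in THF–H2O then gives 27 under almost neutral conditions, where elimination and retro-aldol reaction are slow.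

## Further compounds

F1 | step 5 | methyl (2S)-2-[4-(benzyloxy)-3-methoxyphenyl]-3-(hydroxyimino)-8-methoxy-4-oxochroman-6-carboxylate | COC(=O)c1cc(OC)c2c(c1)C(=O)C(=NO)[C@H](c1ccc(OCc3ccccc3)c(OC)c1)O2
F2 | step 6 | dimethyl (2R,3R)-2-[4-(benzyloxy)-3-methoxyphenyl]-7-methoxy-2,3-dihydrobenzofuran-3,5-dicarboxylate (trans) | COC(=O)c1cc(OC)c2c(c1)[C@@H](C(=O)OC)[C@H](c1ccc(OCc3ccccc3)c(OC)c1)O2
F3 | step 6 | lithium ester enolate of F2, methyl (2S)-2-[4-(benzyloxy)-3-methoxyphenyl]-3-[(lithiooxy)(methoxy)methylidene]-7-methoxy-2,3-dihydrobenzofuran-5-carboxylate | COC(=O)c1cc(OC)c2c(c1)C(=C(OC)O[Li])[C@H](c1ccc(OCc3ccccc3)c(OC)c1)O2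
F4 | step 14 | (3S)-4-[4-(benzyloxy)-3-methoxyphenyl]-3-hydroxybutan-2-one | CC(=O)[C@@H](O)Cc1ccc(OCc2ccccc2)c(OC)c1
F5 | step 14 | dilithium (3S)-4-[4-(benzyloxy)-3-methoxyphenyl]but-1-ene-2,3-diolate | [Li]OC(=C)[C@@H](O[Li])Cc1ccc(OCc2ccccc2)c(OC)c1
F6 | step 14 | (4S)-5-[4-(benzyloxy)-3-methoxyphenyl]-1-BF-1,4-dihydroxypentan-3-one (both C1 epimers) | O=C(CC(O)c1cc(OC)c2c(c1)[C@H](CO[Si](c1ccccc1)(c1ccccc1)C(C)(C)C)[C@H](c1ccc(OCc3ccccc3)c(OC)c1)O2)[C@@H](O)Cc1ccc(OCc2ccccc2)c(OC)c1
F7 | step 15 | (2S,5S)-2-[4-(benzyloxy)-3-methoxybenzyl]-5-BF-3-(trimethylsilyloxy)-2,5-dihydrofuran | COc1cc(C[C@@H]2O[C@H](c3cc(OC)c4c(c3)[C@H](CO[Si](c3ccccc3)(c3ccccc3)C(C)(C)C)[C@H](c3ccc(OCc5ccccc5)c(OC)c3)O4)C=C2O[Si](C)(C)C)ccc1OCc1ccccc1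
A1 | alternative 1 | cis-4-[4-(benzyloxy)-3-methoxybenzyl]-2,2-dichloro-3-[(1R)-1-(2,4,6-triisopropylphenyl)ethoxy]cyclobutan-1-one | O=C1C(Cl)(Cl)[C@H](O[C@H](C)c2c(C(C)C)cc(C(C)C)cc2C(C)C)[C@@H]1Cc1ccc(OCc2ccccc2)c(OC)c1
A2 | alternative 1 | 1-(benzyloxy)-2-methoxy-4-[(2Z)-3-[(1R)-1-(2,4,6-triisopropylphenyl)ethoxy]prop-2-en-1-yl]benzene | COc1cc(C/C=C\O[C@H](C)c2c(C(C)C)cc(C(C)C)cc2C(C)C)ccc1OCc1ccccc1
A3 | alternative 1 | dichloroketene | O=C=C(Cl)Cl
A4 | alternative 2 | (2S,5S)-2-[4-(benzyloxy)-3-methoxybenzyl]-5-[(2R,3R)-2-[4-(benzyloxy)-3-methoxyphenyl]-3-[(benzyloxy)methyl]-7-methoxy-2,3-dihydrobenzofuran-5-yl]dihydrofuran-3(2H)-one | COc1cc(C[C@@H]2O[C@H](c3cc(OC)c4c(c3)[C@H](COCc3ccccc3)[C@H](c3ccc(OCc5ccccc5)c(OC)c3)O4)CC2=O)ccc1OCc1ccccc1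
A5 | alternative 2 | (2S,5S)-5-[4-(benzyloxy)-3-methoxybenzyl]-2-[(2R,3R)-2-[4-(benzyloxy)-3-methoxyphenyl]-3-[(benzyloxy)methyl]-7-methoxy-2,3-dihydrobenzofuran-5-yl]-4-methylidene-1,3-dioxolane | C=C1O[C@@H](c2cc(OC)c3c(c2)[C@H](COCc2ccccc2)[C@H](c2ccc(OCc4ccccc4)c(OC)c2)O3)O[C@H]1Cc1ccc(OCc2ccccc2)c(OC)c1
A6 | alternative 3 | (2R,3R)-5-bromo-3-[(tert-butyldimethylsilyloxy)methyl]-7-methoxy-2-(3-methoxy-4-tosyloxyphenyl)-2,3-dihydrobenzofuran (cis) | Brc1cc(OC)c2c(c1)[C@H](CO[Si](C)(C)C(C)(C)C)[C@H](c1ccc(OS(=O)(=O)c3ccc(C)cc3)c(OC)c1)O2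
A7 | alternative 3 | 4-[(1S,2R)-2-(5-bromo-2-hydroxy-3-methoxyphenyl)-3-(tert-butyldimethylsilyloxy)-1-hydroxypropyl]-2-methoxyphenyl 4-methylbenzenesulfonate | Oc1c(OC)cc(Br)cc1[C@H](CO[Si](C)(C)C(C)(C)C)[C@H](O)c1ccc(OS(=O)(=O)c2ccc(C)cc2)c(OC)c1
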